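Retrosynthesis: the two ester C–O bonds at C7 and C9 are cut first, then the two carbinol C–O bonds at C7 and C9 (back to C–H), then the C1=O bond (back to an allylic CH2); no C–C bond is cut.
Forward: no ring is formed. The tricycle (cyclobutane C4–C5–C11–C10, cyclohexene through C1–C2=C3, cycloheptane through C6–C7–C8–C9) is bought as (+)-α-longipinene 1. C1 is oxidised to enone 2, C7 and then C9 are hydroxylated through alcohol 3 to diol 4, and 4 is acylated twice with 3-methylbut-2-enoyl chloride 5 to give target 6.
Feature behind the key step: the cycloheptane ring holds three contiguous unactivated methylenes C7–C8–C9 between the quaternary carbons C6 (CMe2) and C10. They sit on a rigid, lipophilic C15 cage whose only polar group, the C1–C2=C3 enone, lies on the other side of the cyclobutane, so each hydrogen has one fixed place relative to that anchor and an enzyme pocket can pick the pro-R hydrogens of C7 and C9.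
Stereochemistry: C4, C5, C10 and C11 are carried unchanged from 1; C7 and C9 (both R, oxygens trans) are set by two P450 BM3 variants that replace hydrogen by hydroxyl with retention; the acylation touches no stereocentre.
Numbering (longipinane): C1 = C=O, C2=C3 (methyl on C3), C4 and C11 = cyclobutane CH on C3 and on C1, C5 = cyclobutane CH on C6, C6 = CMe2, C10 = methyl-bearing quaternary carbon.

Key step: step 2

Assumption: commercial (+)-α-longipinene is taken to be the (1R,2S,7R,8R) enantiomer, whose cage is that of the target; variant A (C7-selective on 2) and variant B (C9-selective on 3) do not exist yet and are to be evolved from terpene-accepting P450 BM3 parents (saturation mutagenesis of the haem-pocket residues, GC–MS screening) before step 2 is run.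

Step 1
Reactants: 1 (+)-α-longipinene
Product: 2 (4R,5S,10R,11R)-longipin-2-en-1-one
Conditions: CrO3, 3,5-dimethylpyrazole, CH2Cl2, −20 °C
Reagents that add atoms: chromium trioxide, O=[Cr](=O)=O
Why: Allylic oxidation of a ring methylene by the CrO3–3,5-dimethylpyrazole complex, the reaction type that converts α-pinene into verbenone, should take C1 because it is the only allylic CH2 (the bridgehead C4–H cannot join a planar allyl system, the vinylic methyl is a slower primary site, and oxygen delivered at C3 returns to C1 by allylic transposition of the chromate ester); no stereocentre is formed and the four cage centres are not touched.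

Step 2
Reactants: 2 (4R,5S,10R,11R)-longipin-2-en-1-one
Product: 4 (4R,5S,7R,9R,10R,11R)-7,9-dihydroxylongipin-2-en-1-one, via (7R)-7-hydroxylongipin-2-en-1-one 3 (not isolated)
Conditions: E. coli resting cells co-expressing P450 BM3 variant A and glucose dehydrogenase, air, D-glucose, NADP+ (cat.), KH2PO4/K2HPO4 buffer pH 8.0, 2% DMSO, 25 °C; then cells with variant B and glucose dehydrogenase added to the same vessel, 25 °C
Reagents that add atoms: dioxygen, O=O
Why: Proposed new method: each variant should work by the P450 rebound mechanism, in which the haem oxoiron species (tetravalent iron, porphyrin radical cation), made from O2 and two electrons from NADPH, abstracts one hydrogen atom of the methylene and the carbon radical recombines with the iron-bound hydroxyl before it can invert, so OH takes the place of that hydrogen with retention. The closest known reaction type is the regio- and stereoselective hydroxylation of unactivated ring methylenes in terpenoid and steroid ketones by evolved P450 BM3 variants; this pair of sites on this cage is not known, and the variants must come from directed evolution, variant B being screened on 3. No ring is closed; two C–O bonds form, C7–O in the first stage (giving 3) and C9–O in the second. C7 becomes R because the pocket of variant A offers only the pro-R hydrogen of C7 to the iron, and C9 becomes R because variant B offers only the pro-R hydrogen of C9, which lies on the ring face opposite to the C7 hydroxyl, so a polar residue that binds this hydroxyl away from the haem turns the right face of C9 to the iron. The step needs C7 and C9 over C8 (the most exposed methylene), over the four methyl groups, the cyclobutane C–H bonds and the enone alkene, one face at each site, and no further oxidation of the new alcohols; the substrate contributes its rigidity, its single polar anchor at C1 (joined by the C7 hydroxyl in the second stage), its strong cyclobutane C–H bonds and its electron-poor alkene, whereas the choice among C7, C8 and C9 rests on the evolved pockets.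

Step 3
Reactants: 4 (4R,5S,7R,9R,10R,11R)-7,9-dihydroxylongipin-2-en-1-one; 5 3-methylbut-2-enoyl chloride
Product: 6 (4R,5S,7R,9R,10R,11R)-7,9-bis(3-methylbut-2-enoyloxy)longipin-2-en-1-one
Conditions: 5 (excess), DMAP, pyridine, CH2Cl2, 0 °C to 40 °C
Reagents that add atoms: 3-methylbut-2-enoyl chloride 5, CC(C)=CC(=O)Cl
Why: DMAP-catalysed acylation (acyl transfer through the N-acylpyridinium ion) should esterify both secondary alcohols in spite of their neopentyl-like positions, while pyridine is too weak a base to turn the acid chloride into the vinylketene that would give deconjugated esters; the carbinol C–O bonds stay intact, so C7 and C9 keep their configuration and the enone is a spectator.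

Compound list
1 | (+)-α-longipinene, (1R,2S,7R,8R)-2,6,6,9-tetramethyltricyclo[5.4.0.0(2,8)]undec-9-ene | C1CC[C@@]2(C)[C@@H]3CC=C(C)[C@H]2[C@@H]3C1(C)C | starting material
2 | (4R,5S,10R,11R)-longipin-2-en-1-one | C1CC[C@@]2(C)[C@@H]3C(=O)C=C(C)[C@H]2[C@@H]3C1(C)C | intermediate
3 | (4R,5S,7R,10R,11R)-7-hydroxylongipin-2-en-1-one (formed and consumed in step 2) | O[C@@H]1CC[C@@]2(C)[C@@H]3C(=O)C=C(C)[C@H]2[C@@H]3C1(C)C | intermediate
4 | (4R,5S,7R,9R,10R,11R)-7,9-dihydroxylongipin-2-en-1-one (hydroxyls trans) | O[C@@H]1C[C@@H](O)[C@@]2(C)[C@@H]3C(=O)C=C(C)[C@H]2[C@@H]3C1(C)C | intermediate
5 | 3-methylbut-2-enoyl chloride (senecioyl chloride) | CC(C)=CC(=O)Cl | starting material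
6 | (4R,5S,7R,9R,10R,11R)-7,9-bis(3-methylbut-2-enoyloxy)longipin-2-en-1-one (CNP0105062.1) | CC(C)=CC(=O)O[C@@H]1C[C@@H](OC(=O)C=C(C)C)[C@@]2(C)[C@@H]3C(=O)C=C(C)[C@H]2[C@@H]3C1(C)C | target

Total step count: 3. Longest linear sequence: 3 steps (1 to 2 to 4 to 6); 5 enters in step 3.

Steps most likely to fail, riskiest first

1. Step 2. The evolution campaign may not deliver a variant that prefers C7 or C9 over C8, the most exposed methylene. Hydroxylation may also occur on the wrong face or at a methyl group, a new alcohol may be oxidised on to the ketone, or host ene-reductases may reduce the enone. The fallback uses known chemistry and sets out from 2: the engineered, telescoped cascade is given up for classical preparative microbial hydroxylation with wild-type filamentous fungi, the long-established way to hydroxylate unactivated ring methylenes of sesquiterpenoid and steroid ketones. A panel of growing cultures (Mucor plumbeus, Rhizopus arrhizus, Aspergillus niger, Beauveria bassiana, Cunninghamella elegans) is screened on 2, the culture that forms 3 is run on scale and 3 is isolated by chromatography. Isolated 3 is then screened and fermented in the same way to give 4, where the route is rejoined. What is found by screening is the strain, not the reaction, and each stage is asked for one event only, so a separable mixture of site isomers is still usable. The path makes no new compound (F0).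

2. Step 3. The second acylation may stall at the hindered carbinols (C7 next to CMe2, C9 next to C10), and deprotonation of the acid chloride to the vinylketene may lead to deconjugated 3-methylbut-3-enoates. The fallback sets out from 4 and builds the acyl groups in two stages. Esterification of both alcohols with 2-(diethoxyphosphoryl)acetic acid (DCC, DMAP, CH2Cl2, 0 °C to rt) should give (4R,5S,7R,9R,10R,11R)-7,9-bis[2-(diethoxyphosphoryl)acetoxy]longipin-2-en-1-one F1. A double Horner–Wadsworth–Emmons olefination with acetone (NaH, THF, 0 °C, then acetone in excess) then forms both trisubstituted alkenes directly in conjugation and returns to 6.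

3. Step 1. Over-oxidation, attack at the vinylic methyl group or opening of the strained cyclobutane may consume the material. The fallback sets out from 1 and reaches the enone through the allylic ester and alcohol. Kharasch–Sosnovsky acyloxylation (CuBr cat., tert-butyl perbenzoate, benzene, 80 °C) should give (1S,4R,5S,10R,11R)-longipin-2-en-1-yl benzoate F2, with oxygen expected on the face of the C5 hydrogen, away from the C10 methyl; the C1 configuration is of no consequence. Hydrolysis (KOH, MeOH/H2O, 50 °C) should give (1S,4R,5S,10R,11R)-longipin-2-en-1-ol F3, and MnO2 (CH2Cl2, rt) should oxidise the allylic alcohol to 2.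

Further compounds
F0 | step 2 | none | none
F1 | step 3 | (4R,5S,7R,9R,10R,11R)-7,9-bis[2-(diethoxyphosphoryl)acetoxy]longipin-2-en-1-one | CCOP(=O)(OCC)CC(=O)O[C@@H]1C[C@@H](OC(=O)CP(=O)(OCC)OCC)[C@@]2(C)[C@@H]3C(=O)C=C(C)[C@H]2[C@@H]3C1(C)C
F2 | step 1 | (1S,4R,5S,10R,11R)-longipin-2-en-1-yl benzoate | C1CC[C@@]2(C)[C@@H]3[C@@H](OC(=O)c4ccccc4)C=C(C)[C@H]2[C@@H]3C1(C)C
F3 | step 1 | (1S,4R,5S,10R,11R)-longipin-2-en-1-ol | C1CC[C@@]2(C)[C@@H]3[C@@H](O)C=C(C)[C@H]2[C@@H]3C1(C)C
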